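**Numbering used throughout.** 1 δ-valerolactone; 2 bis(silylmethyl) diol (not isolated); 3 hydroxy allylsilane; 4 aldehyde; 5 α-chloro aldehyde (not isolated); 6 secondary chloroethynyl carbinol; 7 α-chloro ynone; 8 tertiary carbinol; 9 its triflate (not isolated); 10 tertiary propargylic cation (not isolated); 11 cyclised chloroalkyne with exocyclic methylene; 12 axial allylic alcohol; 13 equatorial allylic chloride; 14 dibromide; 15 alkenylborane (not isolated); 16 target.

Ring positions are quoted with the locants of 16 unless an intermediate is named explicitly: C1 = CBr(CH2Br), C2 = CHCl, C3 = CH2, C4 = CHCl, C5 = C(CH3)(CH=CHCl), C6 = CH2.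

## Analysis of the target

Compound 16 is (1S,2R,4S,5S)-1-bromo-1-(bromomethyl)-2,4-dichloro-5-[(Z)-2-chloroethenyl]-5-methylcyclohexane, a pentahalogenated monocyclic monoterpene with a 1-ethyl-1,3-dimethylcyclohexane skeleton (ring C1–C6). It has four stereocentres: the all-carbon quaternary C5, the neopentylic chloride C4, the chloride C2 and the tertiary bromide C1. The chlorovinyl group, both ring chlorines and the tertiary bromine lie on one face; methyl and CH2Br lie on the other. In the chair this puts both chlorines, the methyl and the CH2Br group equatorial, and the chlorovinyl group and the bromine 1,3-diaxial. The sensitive groups are the tertiary bromide (E2, ionisation), the vicinal dibromide (debromination by phosphines, zinc or iodide), two secondary chlorides and a Z-vinyl chloride that isomerises through any allyl cation. Three features make the synthesis hard: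

- The C4 chloride sits beside the quaternary C5. Substitution there is blocked, and ionisation would trigger a 1,2-shift of the unsaturated branch.
- The C2 chloride is equatorial beside the C1 exocyclic carbon. Electrophilic chlorination of a ring alkene enters axially and gives the wrong epimer, and an allylic alcohol at C2 is prone to transposition.
- The Z-chlorovinyl group hangs on a quaternary carbon.

The feature exploited is the C5–C6 bond. It is the only ring bond that is not part of a head-to-tail monoterpene chain, and it joins the quaternary C5 (flanked by the C4 chlorine) to a methylene next to the C1 exocyclic carbon. This is the pattern left by a cation–olefin cyclisation in the presumed biosynthesis.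

## Retrosynthetic reasoning

**16 from 14.** The two vinylic C–H bonds of the Z-chloroalkene are cut back to the chloroalkyne 14. Syn hydroboration followed by protonolysis fixes the Z geometry by mechanism. The alkyne is also the smallest possible two-carbon branch at C5, which the key step needs.

**14 from 13.** The C1–Br and CH2–Br bonds are cut back to the exocyclic alkene 13. The fragile tertiary bromide is therefore made late, by anti addition with axial entry of bromide; the electron-poor chloroalkyne is left alone.

**13 from 12 from 11.** The equatorial C2–Cl bond is cut to the axial allylic alcohol 12, and that C–O bond to the allylic C–H of 11. Chlorine cannot be delivered equatorially as an electrophile, so oxygen is put in axially by a selenium-mediated ene/[2,3] sequence and then inverted by SN2.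

**11 from 8 (key disconnection).** The ring bond C5–C6 is cut. Forward, the tertiary propargylic cation 10, generated from carbinol 8, is captured by the terminal carbon of a 2-substituted allylsilane. One operation closes the six-membered ring, creates the quaternary stereocentre C5 relative to C4 and leaves the C1 exocyclic methylene. The precursor is acyclic with a single controlling stereocentre. The cut is made here, and not at C4–C5 or C1–C6, because it is the biosynthetic bond and because it lets the C4 chlorine be present before the quaternary centre exists.

**8 from 7 from 6 from 4.** The carbinol carbon (future C5) is the aldehyde carbon of 4. It receives a chloroethynyl group, is oxidised, and then receives methyl. In this order the Felkin-controlled epimer of 8 is the one that ionises directly into the productive rotamer. The C4–Cl bond is made by enamine-catalysed α-chlorination of 4 (giving 5), the only reagent-controlled stereocentre of the route.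

**4 from 3 from 1.** The allylsilane C=C and CH2Si carbons are both cut from the lactone carbonyl of 1 (double silylmethyl addition, then Peterson elimination). The aldehyde comes from the liberated primary alcohol 3.

## Alternatives that were turned down

**Alternative 1:** the textbook Diels–Alder disconnection of C5–C6 and C3–C4. The Z-configured β-chloro enal A1 would react with the 2-silyloxydiene A2 to give cyclohexene A3, with C4 and C5 set by the dienophile geometry. It was turned down for four reasons.

- The donor oxygen of A2 necessarily ends para to C5, at C2. The C1 carbon must then be added by α-methylenation, and the resulting exo-methylene ketone must be reduced from the equatorial side; hydrides that attack that way add 1,4 to such enones.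
- The C2 ketone is β to the C4 chlorine, so every enolate or amine step risks E1cB loss of HCl.
- A1 is a vinylogous acid chloride. With a silyl enol ether diene and a Lewis acid, addition–elimination and E/Z scrambling compete, and enantioselective catalysis of this dienophile class is unproven.
- The aldehyde of A3 still needs three steps to become the Z-chlorovinyl group.

The total is no shorter than the chosen route, and it has three soft steps in the endgame.

**Alternative 2:** skeletal remodelling of a p-menthane by anionic oxy-Cope rearrangement. The target skeleton is the [3,3] isomer of the p-menthane skeleton. Dienol A4 would break its ring bond next to the carbinol and bond the isopropenyl terminus to the methyl-bearing ring alkene carbon, giving ketone A5 with C5 set stereospecifically. It was turned down because the halogens do not fit.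

- The C4 chlorine cannot be carried through the rearrangement: as an allylic chloride in a potassium alkoxide it would undergo Grob fragmentation or E2.
- It cannot be added afterwards either, since that would be a substitution at a neopentylic carbon anti-periplanar to a vinyl group that migrates readily.
- The ketone of A5 is again at C2, leaving the same C1/C2 problem as Alternative 1.
- The plain vinyl group would need a Z-selective chloro-olefin metathesis at a quaternary allylic carbon.

**Alternative 3:** the literal biomimetic chloronium cyclisation. A Cl+ source would add to C4 of the acyclic chlorodiene A6, and the terminal isopropenyl group would close C5–C6 to give triene A7, one bromination away from 16. It was turned down for five reasons.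

- Three π-systems compete for Cl+.
- The intermediate is a chloroallyl cation. Rotation within it erases the Z geometry, and the planar chloroallyl unit differs too little from methyl to control C5.
- The remote C2 chloride would have to control the face of chloronium attack at C4, which it cannot.
- Termination by proton loss gives endo/exo alkene mixtures.
- No enantioselective chloronium reagent for carbocyclisation is established.

The chosen route keeps the bond construction of this alternative but replaces Cl+ by ionisation next to a pre-set chloride, chloroallyl by chloroethynyl, and proton loss by silyl loss.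

Key step: step 6

Assumption: in step 3 the (2R,5R) antipode of the catalyst is written as the one that delivers the (2S)-chloro aldehyde 5; if the sense of induction is the opposite, the (2S,5S) catalyst is used and nothing else changes.

## Route

Step 1
Reactants: 1 δ-valerolactone (tetrahydro-2H-pyran-2-one)
Product: 3 5-[(trimethylsilyl)methyl]hex-5-en-1-ol, via bis(silylmethyl) diol 2 (not isolated)
Conditions: Me3SiCH2MgCl (3 equiv), CeCl3, THF, −78 °C to rt; then SiO2, CH2Cl2, rt
Reagents that add atoms: (trimethylsilyl)methylmagnesium chloride, C[Si](C)(C)C[Mg]Cl
Why: Double addition of the organocerium reagent to the lactone carbonyl (cerium suppresses enolisation) gives the bis(β-silyl) tertiary carbinol 2, and silica-promoted Peterson elimination of one β-hydroxysilane arm leaves the 2-substituted allylsilane; the primary alcohol is untouched.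

Step 2
Reactants: 3 5-[(trimethylsilyl)methyl]hex-5-en-1-ol
Product: 4 5-[(trimethylsilyl)methyl]hex-5-enal
Conditions: Dess–Martin periodinane, CH2Cl2, 0 °C to rt
Reagents that add atoms: none
Why: Dess–Martin oxidation of a primary alcohol under mild conditions; the allylsilane is inert to the periodinane at this temperature.

Step 3
Reactants: 4 5-[(trimethylsilyl)methyl]hex-5-enal
Product: 6 (4S)-1,4-dichloro-7-[(trimethylsilyl)methyl]oct-7-en-1-yn-3-ol (both C3 epimers), via α-chloro aldehyde 5 (not isolated)
Conditions: NCS, (2R,5R)-2,5-diphenylpyrrolidine (10 mol %), CH2Cl2, 0 °C; then the cold solution into LiC≡CCl (3 equiv) [from (E)-ClCH=CHCl, MeLi], THF, −78 °C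
Reagents that add atoms: N-chlorosuccinimide, O=C1CCC(=O)N1Cl; lithium chloroacetylide, [Li]C#CCl (made in the flask from (E)-1,2-dichloroethene, Cl/C=C/Cl)
Why: Enamine-catalysed electrophilic α-chlorination sets the C4 stereocentre (target numbering) under catalyst control; the configurationally labile aldehyde 5 is trapped at once by 1,2-addition of the chloroacetylide, the carbinol configuration is irrelevant because it is oxidised next, and the allylsilane is far less nucleophilic than the enamine towards N-chlorosuccinimide.

Step 4
Reactants: 6 (4S)-1,4-dichloro-7-[(trimethylsilyl)methyl]oct-7-en-1-yn-3-ol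
Product: 7 (4S)-1,4-dichloro-7-[(trimethylsilyl)methyl]oct-7-en-1-yn-3-one
Conditions: Dess–Martin periodinane, CH2Cl2, 0 °C
Reagents that add atoms: none
Why: Dess–Martin oxidation of a secondary propargylic alcohol to the ynone under mild conditions that should not epimerise the α-chloro centre.

Step 5
Reactants: 7 (4S)-1,4-dichloro-7-[(trimethylsilyl)methyl]oct-7-en-1-yn-3-one
Product: 8 (3S,4S)-1,4-dichloro-3-methyl-7-[(trimethylsilyl)methyl]oct-7-en-1-yn-3-ol (major epimer; the 3R epimer is carried along)
Conditions: MeMgBr, CeCl3, THF, −78 °C; AcOH quench at −78 °C
Reagents that add atoms: methylmagnesium bromide, C[Mg]Br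
Why: 1,2-Addition of the weakly basic organocerium methyl reagent under Felkin–Anh/Cornforth control by the α-chlorine (attack anti to C–Cl) should give mainly the (3S) carbinol, the epimer whose hydroxyl can stand anti to chlorine in the rotamer needed in step 6; low basicity limits enolisation of the α-chloro ynone and conjugate addition, and the cold acidic quench prevents epoxide formation from the chlorohydrin alkoxide.

Step 6
Reactants: 8 (3S,4S)-1,4-dichloro-3-methyl-7-[(trimethylsilyl)methyl]oct-7-en-1-yn-3-ol (with its 3R epimer)
Product: 11 (1S,2S)-2-chloro-1-(chloroethynyl)-1-methyl-5-methylidenecyclohexane, via tertiary triflate 9 (not isolated), via propargylic cation 10 (not isolated)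
Conditions: Tf2O (1.1 equiv), 2,6-di-tert-butyl-4-methylpyridine (1.5 equiv), CH2Cl2, −78 to −40 °C
Reagents that add atoms: none
Why: The tertiary alcohol is O-triflated in the flask (9) and ionises with the neighbouring C–Cl bond anti-periplanar to the leaving group, giving the weakly chlorine-bridged tertiary propargylic cation 10; triflate is chosen because the β-chlorine and the alkynyl group both retard ionisation. The terminal carbon of the 2-substituted allylsilane then attacks the cationic carbon through a chair transition state (cation–olefin cyclisation, six-membered ring, endo with respect to the allylsilane double bond), and the β-silyl cation collapses to the exocyclic methylene by loss of silicon to triflate, so the position of the new alkene is fixed. The closest known reactions are the acid-mediated SN1 substitution of tertiary propargylic alcohols by allylsilanes (Hosomi–Sakurai type) and allylsilane-terminated cation–olefin cyclisations, and the bond made is the one the presumed biosynthesis makes. The new quaternary stereocentre is controlled by the existing C–Cl stereocentre: chlorine sits anti to the forming bond and hence equatorial, and of the two remaining groups on the cationic carbon the rod-like chloroethynyl group, whose conformational demand is far below that of methyl, takes the crowded inside position that becomes axial, which places it cis to chlorine as in the target. The major (3S) epimer of 8 ionises directly into this rotamer (net retention through chlorine participation), and the minor (3R) epimer should reach it by rotation about the C3–C4 bond of 10, so both carbinol epimers are expected to funnel into one product. The step needs attack at the propargylic and not the allenyl terminus (enforced by ring size), no protodesilylation (the hindered pyridine buffers triflic acid) and ring closure faster than proton loss to an enyne (favoured by the intramolecular allylsilane).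

Step 7
Reactants: 11 (1S,2S)-2-chloro-1-(chloroethynyl)-1-methyl-5-methylidenecyclohexane
Product: 12 (1S,4S,5S)-5-chloro-4-(chloroethynyl)-4-methyl-2-methylidenecyclohexan-1-ol
Conditions: SeO2 (0.5 equiv), t-BuOOH (3 equiv), CH2Cl2, 0 °C to rt
Reagents that add atoms: selenium dioxide, O=[Se]=O; tert-butyl hydroperoxide, CC(C)(C)OO
Why: Riley allylic oxidation: the ene reaction at the exocyclic methylene removes the axial hydrogen at C4 of 11 (the other allylic methylene, C6, is neopentylic and hindered), and the [2,3]-sigmatropic shift returns the double bond to the exocyclic position while delivering oxygen axially, anti to the axial chloroethynyl group and therefore trans to the ring chlorine; the chloroalkyne and the secondary chloride are inert.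

Step 8
Reactants: 12 (1S,4S,5S)-5-chloro-4-(chloroethynyl)-4-methyl-2-methylidenecyclohexan-1-ol
Product: 13 (1S,2S,4R)-2,4-dichloro-1-(chloroethynyl)-1-methyl-5-methylidenecyclohexane
Conditions: PPh3, Cl3CCOCCl3, CH2Cl2, −20 to 0 °C
Reagents that add atoms: hexachloroacetone, ClC(Cl)(Cl)C(=O)C(Cl)(Cl)Cl
Why: Appel-type chlorination with triphenylphosphine and hexachloroacetone, conditions known to convert allylic alcohols into chlorides by SN2 with inversion and little allylic transposition, turns the axial alcohol into the equatorial chloride that electrophilic chlorination cannot give; the phosphine is consumed by hexachloroacetone faster than it can attack the chloroalkyne.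

Step 9
Reactants: 13 (1S,2S,4R)-2,4-dichloro-1-(chloroethynyl)-1-methyl-5-methylidenecyclohexane
Product: 14 (1S,2R,4S,5S)-1-bromo-1-(bromomethyl)-2,4-dichloro-5-(chloroethynyl)-5-methylcyclohexane
Conditions: Br2 (1.0 equiv), CH2Cl2, −78 °C, dark
Reagents that add atoms: bromine, BrBr
Why: Anti addition of bromine through a bromonium ion on the exocyclic alkene; bromide should open it at the tertiary carbon from the axial direction, giving the axial tertiary bromide and the equatorial bromomethyl group, which is also the more stable epimer (the two epimers can equilibrate through the same bromonium ion); the equatorial C–Cl bond lies in the nodal plane of the developing cation and should not migrate, and the electron-poor chloroalkyne does not react with bromine at this temperature.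

Step 10
Reactants: 14 (1S,2R,4S,5S)-1-bromo-1-(bromomethyl)-2,4-dichloro-5-(chloroethynyl)-5-methylcyclohexane
Product: 16 (1S,2R,4S,5S)-1-bromo-1-(bromomethyl)-2,4-dichloro-5-[(Z)-2-chloroethenyl]-5-methylcyclohexane, via alkenylborane 15 (not isolated)
Conditions: (c-C6H11)2BH [from BH3·SMe2, cyclohexene], THF, 0 °C to rt; then AcOH, rt
Reagents that add atoms: none
Why: Syn hydroboration of the 1-chloroalkyne places boron on the chlorine-bearing carbon (15), and protonolysis of the alkenyl C–B bond by acetic acid with retention gives the Z-chloroalkene by mechanism; no other π-bond is left, and alkyl bromides and chlorides are inert to dialkylboranes and acetic acid at room temperature.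

## Compound list

1 | δ-valerolactone (tetrahydro-2H-pyran-2-one) | O=C1CCCCO1 | starting material
2 | 6-(trimethylsilyl)-5-[(trimethylsilyl)methyl]hexane-1,5-diol | OCCCCC(O)(C[Si](C)(C)C)C[Si](C)(C)C | intermediate
3 | 5-[(trimethylsilyl)methyl]hex-5-en-1-ol | OCCCCC(=C)C[Si](C)(C)C | intermediate
4 | 5-[(trimethylsilyl)methyl]hex-5-enal | O=CCCCC(=C)C[Si](C)(C)C | intermediate
5 | (2S)-2-chloro-5-[(trimethylsilyl)methyl]hex-5-enal | O=C[C@@H](Cl)CCC(=C)C[Si](C)(C)C | intermediate
6 | (4S)-1,4-dichloro-7-[(trimethylsilyl)methyl]oct-7-en-1-yn-3-ol (both C3 epimers) | OC(C#CCl)[C@@H](Cl)CCC(=C)C[Si](C)(C)C | intermediate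
7 | (4S)-1,4-dichloro-7-[(trimethylsilyl)methyl]oct-7-en-1-yn-3-one | O=C(C#CCl)[C@@H](Cl)CCC(=C)C[Si](C)(C)C | intermediate
8 | (3S,4S)-1,4-dichloro-3-methyl-7-[(trimethylsilyl)methyl]oct-7-en-1-yn-3-ol (major epimer) | C[C@](O)(C#CCl)[C@@H](Cl)CCC(=C)C[Si](C)(C)C | intermediate
9 | (3S,4S)-1,4-dichloro-3-methyl-7-[(trimethylsilyl)methyl]oct-7-en-1-yn-3-yl trifluoromethanesulfonate | C[C@](OS(=O)(=O)C(F)(F)F)(C#CCl)[C@@H](Cl)CCC(=C)C[Si](C)(C)C | intermediate
10 | (4S)-1,4-dichloro-3-methyl-7-[(trimethylsilyl)methyl]oct-7-en-1-yn-3-ylium | C[C+](C#CCl)[C@@H](Cl)CCC(=C)C[Si](C)(C)C | intermediate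
11 | (1S,2S)-2-chloro-1-(chloroethynyl)-1-methyl-5-methylidenecyclohexane | C[C@@]1(C#CCl)CC(=C)CC[C@@H]1Cl | intermediate
12 | (1S,4S,5S)-5-chloro-4-(chloroethynyl)-4-methyl-2-methylidenecyclohexan-1-ol | C[C@@]1(C#CCl)CC(=C)[C@@H](O)C[C@@H]1Cl | intermediate
13 | (1S,2S,4R)-2,4-dichloro-1-(chloroethynyl)-1-methyl-5-methylidenecyclohexane | C[C@@]1(C#CCl)CC(=C)[C@H](Cl)C[C@@H]1Cl | intermediate
14 | (1S,2R,4S,5S)-1-bromo-1-(bromomethyl)-2,4-dichloro-5-(chloroethynyl)-5-methylcyclohexane | C[C@@]1(C#CCl)C[C@@](Br)(CBr)[C@H](Cl)C[C@@H]1Cl | intermediate
15 | [(Z)-2-[(1S,2S,4R,5S)-5-bromo-5-(bromomethyl)-2,4-dichloro-1-methylcyclohexyl]-1-chloroethenyl]dicyclohexylborane | C[C@@]1(/C=C(\Cl)B(C2CCCCC2)C2CCCCC2)C[C@@](Br)(CBr)[C@H](Cl)C[C@@H]1Cl | intermediate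
16 | (1S,2R,4S,5S)-1-bromo-1-(bromomethyl)-2,4-dichloro-5-[(Z)-2-chloroethenyl]-5-methylcyclohexane | C[C@@]1(/C=C\Cl)C[C@@](Br)(CBr)[C@H](Cl)C[C@@H]1Cl | target

## Step count and least certain steps

Total step count: 10. Longest linear sequence: 10 steps (the route is linear from 1).

**Step 6 (key step).** The β-chlorine and the alkynyl group both slow ionisation, so the triflate may lose a proton to an enyne, or the allylsilane may be protodesilylated before ring closure. Incomplete rotamer equilibration of the cation would also lower the selectivity at the quaternary centre. Fallback: the same C5–C6 bond is closed at the carbonyl stage. Ynone 7 is treated with TiCl4 in CH2Cl2 at −78 °C (intramolecular Hosomi–Sakurai addition of the allylsilane to the ketone) to give (2S)-2-chloro-1-(chloroethynyl)-5-methylidenecyclohexan-1-ol F1. The tertiary propargylic alcohol F1 is then methylated by SN1 substitution with AlMe3. In the ring cation the C–Cl bond should stand axial to avoid the exocyclic alkynyl group, and methyl should enter anti to chlorine, which leaves the alkyne cis to chlorine. The route is rejoined at 11.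

**Step 7.** Oxidation may occur at the neopentylic allylic methylene instead, run on to the enone, or deliver oxygen equatorially. Fallback: the equatorial chloride is installed through carbonyl chemistry. Ozonolysis of 11 (O3, then Me2S; the chloroalkyne is inert) gives (3S,4S)-4-chloro-3-(chloroethynyl)-3-methylcyclohexan-1-one F2. Kinetic axial bromination on the unhindered side with PhNMe3Br3 gives (2S,4S,5S)-2-bromo-4-chloro-5-(chloroethynyl)-5-methylcyclohexan-1-one F3. SN2 displacement with LiCl in DMF inverts it to (2R,4S,5S)-2,4-dichloro-5-(chloroethynyl)-5-methylcyclohexan-1-one F4. Non-basic methylenation with Cp2Ti(μ-Cl)(μ-CH2)AlMe2 then gives 13, so this detour also bypasses step 8.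

**Step 8.** The axial C–O bond is aligned with the exocyclic π-bond, so allylic transposition to the primary chloride (SN2′) or E2 loss to a diene may compete with direct displacement. Fallback: the displacement is moved to a non-allylic, carbonyl-activated carbon. Ozonolysis of 12 gives (2S,4S,5S)-4-chloro-5-(chloroethynyl)-2-hydroxy-5-methylcyclohexan-1-one F5. Appel chlorination (PPh3, CCl4) then proceeds with inversion to the α-chloro ketone F4 already described under step 7, which is methylenated as there to 13.

**Step 5.** The α-chloro ynone may enolise and epimerise at the chlorine-bearing carbon, or suffer conjugate addition or halogen–metal exchange at the chloroalkyne. Fallback: the order of the two carbonyl additions is reversed. Aldehyde 5 (made as in step 3) is treated with MeMgBr to give (3S)-3-chloro-6-[(trimethylsilyl)methyl]hept-6-en-2-ol F6. Dess–Martin oxidation gives the much less acidic (3S)-3-chloro-6-[(trimethylsilyl)methyl]hept-6-en-2-one F7, and lithium chloroacetylide then gives 8. This material would be enriched in the (3R) epimer, so this variant relies fully on rotamer equilibration of cation 10 in step 6.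

## Further compounds

F1 | step 6 | (2S)-2-chloro-1-(chloroethynyl)-5-methylidenecyclohexan-1-ol (either C1 epimer) | OC1(C#CCl)CC(=C)CC[C@@H]1Cl
F2 | step 7 | (3S,4S)-4-chloro-3-(chloroethynyl)-3-methylcyclohexan-1-one | C[C@@]1(C#CCl)CC(=O)CC[C@@H]1Cl
F3 | step 7 | (2S,4S,5S)-2-bromo-4-chloro-5-(chloroethynyl)-5-methylcyclohexan-1-one | C[C@@]1(C#CCl)CC(=O)[C@@H](Br)C[C@@H]1Cl
F4 | step 7 | (2R,4S,5S)-2,4-dichloro-5-(chloroethynyl)-5-methylcyclohexan-1-one | C[C@@]1(C#CCl)CC(=O)[C@H](Cl)C[C@@H]1Cl
F5 | step 8 | (2S,4S,5S)-4-chloro-5-(chloroethynyl)-2-hydroxy-5-methylcyclohexan-1-one | C[C@@]1(C#CCl)CC(=O)[C@@H](O)C[C@@H]1Cl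
F6 | step 5 | (3S)-3-chloro-6-[(trimethylsilyl)methyl]hept-6-en-2-ol (both C2 epimers) | CC(O)[C@@H](Cl)CCC(=C)C[Si](C)(C)C
F7 | step 5 | (3S)-3-chloro-6-[(trimethylsilyl)methyl]hept-6-en-2-one | CC(=O)[C@@H](Cl)CCC(=C)C[Si](C)(C)C
A1 | alternative 1 | (Z)-3-chloro-2-methylprop-2-enal | O=C/C(C)=C\Cl
A2 | alternative 1 | 2-[(triisopropylsilyl)oxy]buta-1,3-diene | C=CC(=C)O[Si](C(C)C)(C(C)C)C(C)C
A3 | alternative 1 | (1S,6S)-6-chloro-1-methyl-4-[(triisopropylsilyl)oxy]cyclohex-3-ene-1-carbaldehyde | C[C@@]1(C=O)CC=C(O[Si](C(C)C)(C(C)C)C(C)C)C[C@@H]1Cl
A4 | alternative 2 | (1R)-4-methyl-1-(prop-1-en-2-yl)cyclohex-3-en-1-ol | CC1=CC[C@@](O)(C(C)=C)CC1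
A5 | alternative 2 | (4S)-4-ethenyl-2,4-dimethylcyclohexan-1-one (both C2 epimers) | C[C@@]1(C=C)CC(C)C(=O)CC1
A6 | alternative 3 | (1Z,3Z,6R)-1,6-dichloro-3,7-dimethylocta-1,3,7-triene | Cl/C=C\C(C)=C/C[C@@H](Cl)C(C)=C
A7 | alternative 3 | (1S,2S,4R)-2,4-dichloro-1-[(Z)-2-chloroethenyl]-1-methyl-5-methylidenecyclohexane | C[C@@]1(/C=C\Cl)CC(=C)[C@H](Cl)C[C@@H]1Cl
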